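**Plan**

Numbering: ring A carries C1 (CO2H), C2 (OH) and C6 (chain); the chain runs from C1′ (on C6) to C12′ (on phenyl ring B).
Retrosynthesis cuts the C2–O bond first (carboxylate-directed C–H hydroxylation), then C1′–C2′ (lateral alkylation of the 2-methylbenzoic acid dianion), then C12′–C(ipso, ring B) (copper-catalysed Grignard coupling).
Forward: both benzene rings are bought and no ring is formed. The chain is joined to ring B first, then to the methyl carbon of ring A, and the C2–O bond is made last.
Enabling feature: C2–H lies ortho to the C1 carboxyl group and the other ortho position, C6, is blocked by the 12-phenyldodecyl chain, so the carboxylate can direct palladium to a single C–H bond through a five-membered palladacycle.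
Stereochemistry: the target has no stereocentre and no stereogenic double bond, so nothing has to be set.

Key step: step 4

Assumption: the SMILES carries no stereo-element, so "single enantiomer" is read as the one achiral constitution shown; phenylmagnesium bromide and LDA are used as purchased solutions.

**Route**

Step 1
Reactants: 1 phenylmagnesium bromide; 2 11-bromoundecan-1-ol
Product: 5 11-phenylundecan-1-ol, via bromomagnesium 11-bromoundecan-1-olate 3 (not isolated), via bromomagnesium 11-phenylundecan-1-olate 4 (not isolated)
Conditions: 1 (2.5 equiv, 1.0 M in THF), Li2CuCl4 (5 mol %), THF, −20 °C → rt; then 1 M HCl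
Reagents that add atoms: none
Why: Kochi-type copper-catalysed Grignard cross-coupling, in which the first equivalent of 1 only deprotonates the hydroxyl group (giving 3, an in-flask protection) and the phenylcopper species formed from Li2CuCl4 then displaces the unhindered primary bromide, so that acidification of 4 should release 5.

Step 2
Reactants: 5 11-phenylundecan-1-ol
Product: 7 (11-bromoundecyl)benzene, via triphenyl[(11-phenylundecyl)oxy]phosphonium bromide 6 (not isolated)
Conditions: CBr4, PPh3, CH2Cl2, 0 °C → rt
Reagents that add atoms: carbon tetrabromide, BrC(Br)(Br)Br
Why: Appel reaction, in which PPh3/CBr4 turn the primary alcohol into alkoxyphosphonium bromide 6 and bromide opens it by SN2 at the unhindered carbon with loss of triphenylphosphine oxide, the phenyl ring and saturated chain being inert.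

Step 3
Reactants: 8 2-methylbenzoic acid; 7 (11-bromoundecyl)benzene
Product: 11 2-(12-phenyldodecyl)benzoic acid, via lithium 2-(lithiomethyl)benzoate (dianion of 8) 9 (not isolated), via lithium 2-(12-phenyldodecyl)benzoate 10 (not isolated)
Conditions: 8 (1.3 equiv), LDA (2.7 equiv, commercial solution), THF, 0 °C; then 7 (1.0 equiv), 0 °C → rt; then 1 M HCl
Reagents that add atoms: none
Why: Lateral (benzylic) lithiation of 2-methylbenzoic acid, in which two equivalents of LDA give the carboxylate-stabilised benzylic dianion 9, whose carbanion carbon is far more nucleophilic than the carboxylate oxygen and should alkylate the primary bromide 7 by SN2, giving 11 after acidification of 10.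

Step 4
Reactants: 11 2-(12-phenyldodecyl)benzoic acid
Product: 14 2-hydroxy-6-(12-phenyldodecyl)benzoic acid (target), via potassium 2-(12-phenyldodecyl)benzoate 12 (not isolated), via potassium 2-hydroxy-6-(12-phenyldodecyl)benzoate 13 (not isolated)
Conditions: Pd(OAc)2 (10 mol %), KOAc (2 equiv), p-benzoquinone (1 equiv), O2 (1 atm), DMA, 115 °C; then 1 M HCl
Reagents that add atoms: dioxygen, O=O
Why: Acetate converts 11 into potassium carboxylate 12, which binds Pd(II) through oxygen and delivers it to C2–H, the only free position ortho to C1, where concerted metalation–deprotonation gives a five-membered aryl-palladium(II) carboxylate; dioxygen (with benzoquinone as a π-acidic promoter ligand that is not consumed in the net equation) oxidises this palladacycle, and C2–O bond formation with protonolysis releases potassium salicylate 13 and Pd(II). The closest known reaction type is the Pd(II)-catalysed, carboxylate-directed ortho-C–H hydroxylation of benzoic acids with 1 atm O2 in DMA with KOAc and benzoquinone, a method established for ortho-substituted benzoic acids. No ring is closed in the product (the palladacycle is only a transient intermediate) and no stereocentre is formed. Site selectivity is needed among C2–H, the benzylic C1′ methylene and the other aryl C–H bonds of rings A and B: ring B carries no directing group, C6 is blocked by the chain, and palladation at C1′ would need a slower C(sp3)–H cleavage through a six-membered palladacycle, so C2–H should react. Over-oxidation is excluded because the product has no ortho C–H left, and the substrate is kept as its potassium salt at 115 °C to disfavour decarboxylation of the 6-alkylsalicylate before acidification liberates 14.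

**Compound list**

1 | phenylmagnesium bromide | Br[Mg]c1ccccc1 | starting material
2 | 11-bromoundecan-1-ol | OCCCCCCCCCCCBr | starting material
3 | bromomagnesium 11-bromoundecan-1-olate | Br[Mg]OCCCCCCCCCCCBr | intermediate (not isolated)
4 | bromomagnesium 11-phenylundecan-1-olate | Br[Mg]OCCCCCCCCCCCc1ccccc1 | intermediate (not isolated)
5 | 11-phenylundecan-1-ol | OCCCCCCCCCCCc1ccccc1 | intermediate
6 | triphenyl[(11-phenylundecyl)oxy]phosphonium bromide | [Br-].c1ccccc1CCCCCCCCCCCO[P+](c1ccccc1)(c1ccccc1)c1ccccc1 | intermediate (not isolated)
7 | (11-bromoundecyl)benzene | BrCCCCCCCCCCCc1ccccc1 | intermediate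
8 | 2-methylbenzoic acid | Cc1ccccc1C(=O)O | starting material
9 | lithium 2-(lithiomethyl)benzoate (dianion of 2-methylbenzoic acid) | [Li+].[Li+].[CH2-]c1ccccc1C(=O)[O-] | intermediate (not isolated)
10 | lithium 2-(12-phenyldodecyl)benzoate | [Li+].[O-]C(=O)c1ccccc1CCCCCCCCCCCCc1ccccc1 | intermediate (not isolated)
11 | 2-(12-phenyldodecyl)benzoic acid | O=C(O)c1ccccc1CCCCCCCCCCCCc1ccccc1 | intermediate
12 | potassium 2-(12-phenyldodecyl)benzoate | [K+].[O-]C(=O)c1ccccc1CCCCCCCCCCCCc1ccccc1 | intermediate (not isolated)
13 | potassium 2-hydroxy-6-(12-phenyldodecyl)benzoate | [K+].[O-]C(=O)c1c(O)cccc1CCCCCCCCCCCCc1ccccc1 | intermediate (not isolated)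
14 | 2-hydroxy-6-(12-phenyldodecyl)benzoic acid | O=C(O)c1c(O)cccc1CCCCCCCCCCCCc1ccccc1 | target

**Summary**

Total step count: 4.
Longest linear sequence: 4 steps (2 → 5 → 7 → 11 → 14).

**Steps most likely to fail**

Step 4. Turnover may stall because the salicylate product chelates palladium(II). At 115 °C, palladium-mediated protodecarboxylation of the 2,6-disubstituted acid or oxidation at benzylic C1′ (lactonisation) may also erode the material. The fallback keeps the carboxylate as the directing group but replaces direct oxygenation by halogenation and substitution at lower temperature. It sets out from 11: iridium(III)-catalysed, carboxylate-directed ortho-C–H iodination at room temperature (Cp*Ir(III) catalyst, N-iodosuccinimide, hexafluoroisopropanol) should give 2-iodo-6-(12-phenyldodecyl)benzoic acid F1. Copper-catalysed Ullmann-type hydroxylation of this ortho-iodobenzoic acid (Cu2O cat., KOH, water/DMSO, about 90 °C, then HCl) comes back to the route at 14.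

Step 3. Proton transfer to the dianion, elimination on the bromide, and self-condensation of the dianion (attack of the benzylic carbanion on a second carboxylate) may outrun the SN2 alkylation by a long, poorly soluble bromide. The fallback forms the C1′–C2′ linkage by olefination instead of alkylation and sets out from 7. Heating 7 with triphenylphosphine should give (11-phenylundecyl)triphenylphosphonium bromide F2. Its ylide (NaHMDS, THF) should undergo Wittig reaction with commercial methyl 2-formylbenzoate to give methyl 2-(12-phenyldodec-1-en-1-yl)benzoate F3 as an E/Z mixture of no consequence. Hydrogenation (H2, Pd/C, ethyl acetate) should give methyl 2-(12-phenyldodecyl)benzoate F4, and saponification (LiOH, THF/MeOH/water, then HCl) comes back to the route at 11.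

Step 1. Oxidative homocoupling of the aryl Grignard reagent and halogen–magnesium exchange or reduction of the bromide may compete with cross-coupling, which can also be slowed by aggregation of the poorly soluble bromomagnesium alkoxide. The fallback attaches ring B by electrophilic acylation instead of organometallic coupling and sets out from 2. Jones oxidation should give 11-bromoundecanoic acid F5, and thionyl chloride should convert it into 11-bromoundecanoyl chloride F6. Friedel–Crafts acylation of benzene (AlCl3, 0 °C) should give 11-bromo-1-phenylundecan-1-one F7. Ionic hydrogenation of the aryl ketone (Et3SiH, trifluoroacetic acid) comes back to the route at 7, so that 5 and step 2 are bypassed.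

**Further compounds**

F1 | step 4 | 2-iodo-6-(12-phenyldodecyl)benzoic acid | O=C(O)c1c(I)cccc1CCCCCCCCCCCCc1ccccc1
F2 | step 3 | (11-phenylundecyl)triphenylphosphonium bromide | [Br-].c1ccccc1CCCCCCCCCCC[P+](c1ccccc1)(c1ccccc1)c1ccccc1
F3 | step 3 | methyl 2-(12-phenyldodec-1-en-1-yl)benzoate (E/Z mixture) | COC(=O)c1ccccc1C=CCCCCCCCCCCc1ccccc1
F4 | step 3 | methyl 2-(12-phenyldodecyl)benzoate | COC(=O)c1ccccc1CCCCCCCCCCCCc1ccccc1
F5 | step 1 | 11-bromoundecanoic acid | OC(=O)CCCCCCCCCCBr
F6 | step 1 | 11-bromoundecanoyl chloride | ClC(=O)CCCCCCCCCCBr
F7 | step 1 | 11-bromo-1-phenylundecan-1-one | O=C(CCCCCCCCCCBr)c1ccccc1
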